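# Total synthesis proposal for ferugin through a hydroxyl-directed cyclopropanation and reductive opening

## Analysis of the target

Ferugin (37) is a daucane sesquiterpenoid ester. A cyclopentane (C1–C5) and a cycloheptane (C1, C5–C10) share the C1–C5 bond in a trans-fused bicyclo[5.3.0]decane. C1 is quaternary and carries the methyl C15, C4 is the isopropyl carbinol, C5 is the ring-fusion CH, C6 carries the 4-hydroxybenzoate, C8 carries the exocyclic methylene C14, and C9 is a free secondary carbinol. The five stereocentres are (1R,4R,5S,6S,9S). Taking the face of C15 as β, the C4 hydroxyl is β, whereas H5, the C6 acyloxy group and the C9 hydroxyl are α. C4, C5, C1 and C6 form a contiguous array in which C5 is a methine wedged between two fully substituted carbons and an oxygenated carbon. The sensitive groups are the tertiary alcohol (dehydration), the secondary allylic alcohol next to the 1,1-disubstituted alkene (ionisation, allylic transposition), and the phenolic ester with its free phenol (base, acyl transfer). The difficulty is to place the angular methyl on a seven-membered ring with little conformational bias, and to relate C9 to the distant C1/C4/C5/C6 array. The strategy rests on one feature: C15 sits on C1 directly beside C5, and C5 is flanked by the oxygen-bearing C4 and C6. A C1=C5 alkene between a masked C4 ketone and a C6 hydroxyl therefore lets the C6 oxygen deliver C15 as a cyclopropane methylene, and lets the C4 ketone later release it as the methyl group.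

## Retrosynthetic reasoning

**C9 configuration and unmasking (37 from 36 from 35).** No skeletal bond is cut. The target is traced to the bis-ester 36 and then to the C9-epimeric allylic alcohol 35. C9 is 1,3-related to the axial C15 methyl, so a hydride reagent should reach a C9 ketone from the α face and give the 9β alcohol. The forward path therefore inverts C9 by a Mitsunobu reaction. One methanolysis then removes the temporary C9 acyl group and the phenol silyl ether.

**C8–C14 bond (35 from 34 from 31).** The exocyclic methylene is cut back to the C9 ketone 31, where C8 is an α-carbon. Adding C14 late keeps every earlier intermediate free of a second alkene and confines the fragile allylic alcohol to the last three steps. The forward reaction must enolise toward C8 and not toward C10, which is neopentyl, and then reduce the enone 34 at the carbonyl only.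

**Ester C–O bond (31 from 26 and 29; 29 from 27).** The acyl–oxygen bond at C6 is cut to the diol ketone 26 and the silyl-protected acid 29, made from 4-hydroxybenzoic acid (27). The ester enters only after all strongly reducing and organometallic steps.

**C6 configuration (26 from 24 from 23).** The hydroxyl that steers the key step must lie on the β face, but the target has C6–O on the α face. C6 is attached to C5, which lies between two quaternary carbons, so an SN2 inversion there is unattractive. C6 is instead taken through the ketone 24 and reduced with hydride delivered from the β-oriented C4 hydroxyl. The same oxidation of triol 23 also provides the C9 ketone needed later.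

**C4–isopropyl bond (22 from 21; 23 from 22).** The tertiary carbinol is cut to the C4 ketone 21. The forward addition must take place on the α face, away from the C15 methyl and from C6.

**C5–C15 bond (21 from 19 from 18).** The methyl group and H5 are traced back to the cyclopropyl ketone 19, in which C15 bridges C1 and C5. In this bicyclo[3.1.0]hexan-2-one unit only the external C5–C15 bond is aligned with the carbonyl π system, so reductive cleavage must leave C15 on C1. Ketone 19 comes from ketal 18 by hydrolysis.

**C15–C1 and C15–C5 bonds, the key step (18 from 14 and 15).** The cyclopropane is cut to the allylic alcohol 14 and diiodomethane (15). This is the only step that builds the quaternary centre, and it does so under the control of a neighbouring hydroxyl.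

**C5–C6 bond and C6 carbinol (14 from 13 from 12 from 11).** The seven-membered ring is opened at C5–C6 to the iodo aldehyde 11, to be closed by a Nozaki–Hiyama–Kishi reaction. A ring closure cannot be relied on to relate C6 to the remote C9, so the epimers 12 are oxidised to enone 13 and C6 is set by a reagent-controlled CBS reduction.

**Functional-group preparation (11 from 10 from 9 from 8 from 7).** The aldehyde comes from the terminal alkene of 10, the ketal and the vinyl iodide from the enone of 8, and the silyl ether from the alcohol 7.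

**C1–C10 bond (7 from 3 and 4; 3 from 2 from 1).** The enone 7 is cut between C1 and C10. Epoxide 4 supplies C6–C10 with the C9 stereocentre already in place. The sulfone ketal 3 acts as a β-acyl vinyl anion equivalent and is made from cyclopent-2-en-1-one (1) through 2. A vinylogous aldol disconnection of C9–C10 was not used, because a five-membered enone enolises toward the ring and the regiochemistry of the dienolate could not be guaranteed.

## Alternatives that were turned down

**Alternative 1:** Close the cyclopentane last by an intramolecular aldol reaction.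
- Disconnection and key step: the C4–C5 bond is cut. The diketone A1, a cycloheptanone carrying at C1 the methyl group and a 4-methyl-3-oxopentyl chain with C9 masked as a ketal, would be treated with an alkoxide base under equilibrating conditions. Its C5 enolate would add to the isopropyl ketone to give the aldol A2.
- For: the quaternary C1 could be set early by an asymmetric conjugate addition. One step would create C4 and C5. A2 is the C9-ketal analogue of compound 24 of the chosen route and would be reached in fewer steps, with no temporary ring and no inversion at C6.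
- Against: three stereochemical questions (the ring fusion, and which of OH and isopropyl at C4 ends up cis to C15) would be left to the position of a reversible tertiary aldol equilibrium, which often favours the open diketone. The ketone can also enolise toward C7. A2 would stay prone to retro-aldol cleavage in every later basic step.
- Comparison: alternative 1 is stronger on step count. The chosen strategy instead sets C1, C5 and C4 kinetically, each by an identified neighbouring group.

**Alternative 2:** Build the cycloheptadiene by vinylcarbenoid cyclopropanation and Cope rearrangement.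
- Disconnection and key step: the C7–C8 and C1–C10 bonds are cut. The silyloxy diene A3 would react with the diazo ester A4 under a dirhodium tetracarboxylate catalyst. Cyclopropanation of the enol ether followed by rearrangement of the cis-divinylcyclopropane would give A5.
- For: the route is convergent. One step forms the seven-membered ring, the quaternary C1 and the C14 carbon, and a chiral catalyst could add to substrate control. On convergence it is stronger than the chosen route.
- Against: the Cope step must create the quaternary C1 from a tetrasubstituted cyclopentene terminus through a crowded boat transition state. Facial control rests only on the adjacent C4 centre, whose two substituents differ little in size. A5 also has the wrong oxidation pattern: C14 is an ester on an endocyclic C8=C9 alkene and C6 is an enol ether. Correcting this needs an ester-to-methylene transposition with introduction of the C9 oxygen, plus separate control of H5 and C6, which uses up the steps saved.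
- Comparison: the chosen strategy gives a stereochemical relay from C6 to C1/C5 and then to C4, followed by a conventional end game.

**Alternative 3:** Fold an acyclic chain by a ketone-initiated cationic bicyclisation.
- Disconnection and key step: C4–C5 and C1–C10 are cut together. In A6 a Lewis acid would activate the isopropyl ketone, the E-alkene would attack through C5, and the C1 cation would be trapped by the silyl enol ether to give A7.
- For: this is the shortest route. One operation would make both rings and three stereocentres, and anti addition across the E-alkene would give the trans fusion. On step economy it is clearly stronger.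
- Against: a complexed ketone is a weak initiator for an alkene deactivated by the allylic silyloxy group at C6, and that C–O bond can itself ionise. The silyl enol ether is the best nucleophile present and would attack the activated ketone or be cleaved first. Seven-membered ring closure onto the C1 cation must compete with proton loss.
- Comparison: the chosen strategy confines the risk to one well-understood directed cyclopropanation.

Key step: step 11

Remarks on naming and one assumption:
- Names of bicyclic compounds use daucane numbering. "Nor" marks carbons not yet present, and "5,15-cyclo" marks the temporary C5–C15 bond. β is the face of C15.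
- Compounds 2 and 3 are racemic; 5, 6, 12, 32 and 33 are epimer mixtures at centres that are removed later.
- Assumption: external hydride adds to the C9 ketone of 34 from the α face, opposite the C15 methyl, so step 21 gives the 9β alcohol 35, which step 22 inverts.

## Route

Step 1
Reactants: 1 cyclopent-2-en-1-one
Product: 2 3-(phenylsulfonyl)cyclopentan-1-one (racemic)
Conditions: PhSO2Na, AcOH, H2O/EtOH, rt
Reagents that add atoms: sodium benzenesulfinate, [Na+].[O-]S(=O)c1ccccc1
Why: Conjugate (Michael) addition of benzenesulfinic acid, formed in the flask, to the enone; sulfur is the nucleophilic atom and the product is a stable β-sulfonyl ketone.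

Step 2
Reactants: 2 3-(phenylsulfonyl)cyclopentan-1-one
Product: 3 7-(phenylsulfonyl)-1,4-dioxaspiro[4.4]nonane (racemic)
Conditions: HOCH2CH2OH, TsOH·H2O (cat.), toluene, reflux, Dean–Stark
Reagents that add atoms: ethylene glycol, OCCO
Why: Acid-catalysed ketalisation with removal of water; the β-sulfonyl group is lost only under base, so it survives, and the ketal leaves the sulfone α-hydrogen as the only acidic site.

Step 3
Reactants: 3 7-(phenylsulfonyl)-1,4-dioxaspiro[4.4]nonane; 4 (R)-2-(but-3-en-1-yl)oxirane
Product: 7 3-[(2R)-2-hydroxyhex-5-en-1-yl]cyclopent-2-en-1-one, via hydroxy sulfone ketal 5 (not isolated), via hydroxy sulfonyl ketone 6 (not isolated)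
Conditions: n-BuLi, THF/DMPU, −78 °C; then 4, −78 → 0 °C; 2 M aq HCl, rt; then aq K2CO3 (pH 10), rt
Reagents that add atoms: water, O
Why: The α-sulfonyl carbanion opens the terminal epoxide at its CH2 carbon (SN2), forming C1–C10 without touching the C9 stereocentre. Ketal hydrolysis then gives a β-sulfonyl ketone, which loses benzenesulfinate by E1cB elimination through the C5 enolate, the only position from which the sulfone is β, so the C1=C5 enone forms regiospecifically.

Step 4
Reactants: 7 3-[(2R)-2-hydroxyhex-5-en-1-yl]cyclopent-2-en-1-one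
Product: 8 3-[(2R)-2-{[tert-butyl(dimethyl)silyl]oxy}hex-5-en-1-yl]cyclopent-2-en-1-one
Conditions: t-BuMe2SiCl, imidazole, DMF, rt
Reagents that add atoms: tert-butyldimethylsilyl chloride, CC(C)(C)[Si](C)(C)Cl
Why: Standard silylation of a secondary alcohol; the bulky, non-coordinating silyl ether is kept until after the cyclopropane has been opened.

Step 5
Reactants: 8 3-[(2R)-2-{[tert-butyl(dimethyl)silyl]oxy}hex-5-en-1-yl]cyclopent-2-en-1-one
Product: 9 3-[(2R)-2-{[tert-butyl(dimethyl)silyl]oxy}hex-5-en-1-yl]-2-iodocyclopent-2-en-1-one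
Conditions: I2, pyridine, CH2Cl2, rt, dark
Reagents that add atoms: iodine, II
Why: α-Iodination of an enone by conjugate addition of pyridine, iodination of the enolate and elimination; the isolated terminal alkene adds iodine only reversibly and is recovered.

Step 6
Reactants: 9 3-[(2R)-2-{[tert-butyl(dimethyl)silyl]oxy}hex-5-en-1-yl]-2-iodocyclopent-2-en-1-one
Product: 10 tert-butyl{[(2R)-1-(6-iodo-1,4-dioxaspiro[4.4]non-6-en-7-yl)hex-5-en-2-yl]oxy}dimethylsilane
Conditions: Me3SiOCH2CH2OSiMe3, Me3SiOTf (cat.), CH2Cl2, −78 → −20 °C
Reagents that add atoms: 1,2-bis(trimethylsilyloxy)ethane, C[Si](C)(C)OCCO[Si](C)(C)C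
Why: Aprotic Noyori ketalisation, which converts enones to dioxolanes without migration of the double bond and leaves the silyl ether intact; the ketal turns the electron-poor enone alkene into an electron-rich one for step 11.

Step 7
Reactants: 10 tert-butyl{[(2R)-1-(6-iodo-1,4-dioxaspiro[4.4]non-6-en-7-yl)hex-5-en-2-yl]oxy}dimethylsilane
Product: 11 (4R)-4-{[tert-butyl(dimethyl)silyl]oxy}-5-(6-iodo-1,4-dioxaspiro[4.4]non-6-en-7-yl)pentanal
Conditions: OsO4 (cat.), NaIO4, 2,6-lutidine, dioxane/H2O, rt
Reagents that add atoms: osmium tetroxide, O=[Os](=O)(=O)=O; sodium periodate, [Na+].[O-]I(=O)(=O)=O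
Why: Lemieux–Johnson cleavage; OsO4 dihydroxylates the unhindered monosubstituted alkene far faster than the tetrasubstituted iodoalkene, and periodate cleaves the diol to the C6 aldehyde.

Step 8
Reactants: 11 (4R)-4-{[tert-butyl(dimethyl)silyl]oxy}-5-(6-iodo-1,4-dioxaspiro[4.4]non-6-en-7-yl)pentanal
Product: 12 (9R)-9-[(tert-butyldimethylsilyl)oxy]-4,4-(ethylenedioxy)-11,12,13,14,15-pentanordauc-1(5)-en-6-ol (both C6 epimers)
Conditions: CrCl2 (excess), NiCl2 (cat.), DMSO/THF, rt, high dilution
Reagents that add atoms: none
Why: Intramolecular Nozaki–Hiyama–Kishi reaction: zerovalent nickel inserts into the C–I bond, transmetalation gives an alkenyl species of trivalent chromium, and this adds chemoselectively to the aldehyde to close the seven-membered ring at C5–C6. The ketal carbon next to the metalated carbon cannot β-eliminate because that would need a cyclic allene; no control at C6 is claimed.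

Step 9
Reactants: 12 (9R)-9-[(tert-butyldimethylsilyl)oxy]-4,4-(ethylenedioxy)-11,12,13,14,15-pentanordauc-1(5)-en-6-ol
Product: 13 (9R)-9-[(tert-butyldimethylsilyl)oxy]-4,4-(ethylenedioxy)-11,12,13,14,15-pentanordauc-1(5)-en-6-one
Conditions: Dess–Martin periodinane, NaHCO3, CH2Cl2, 0 °C → rt
Reagents that add atoms: none
Why: Dess–Martin oxidation of the allylic alcohol under buffered conditions that spare ketal and silyl ether; both C6 epimers converge on one enone.

Step 10
Reactants: 13 (9R)-9-[(tert-butyldimethylsilyl)oxy]-4,4-(ethylenedioxy)-11,12,13,14,15-pentanordauc-1(5)-en-6-one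
Product: 14 (6R,9R)-9-[(tert-butyldimethylsilyl)oxy]-4,4-(ethylenedioxy)-11,12,13,14,15-pentanordauc-1(5)-en-6-ol
Conditions: (S)-1-methyl-3,3-diphenyltetrahydro-1H,3H-pyrrolo[1,2-c][1,3,2]oxazaborole (0.3 equiv), BH3·SMe2, THF, −30 °C; MeOH
Reagents that add atoms: none
Why: Corey–Bakshi–Shibata reduction; the carbonyl is flanked by a fully substituted alkenyl carbon bearing the spiro ketal (large) and by the C7 methylene (small), so the (S)-oxazaborolidine should deliver hydride to give the 6R carbinol by reagent control, trans to the C9 silyl ether.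

Step 11
Reactants: 14 (6R,9R)-9-[(tert-butyldimethylsilyl)oxy]-4,4-(ethylenedioxy)-11,12,13,14,15-pentanordauc-1(5)-en-6-ol; 15 diiodomethane
Product: 18 (1S,5R,6R,9R)-9-[(tert-butyldimethylsilyl)oxy]-4,4-(ethylenedioxy)-5,15-cyclo-11,12,13,14-tetranordaucan-6-ol, via ethylzinc alkoxide 16 (not isolated), via iodomethylzinc alkoxide 17 (not isolated)
Conditions: Et2Zn (5 equiv), CH2I2 (10 equiv), CH2Cl2, −10 °C → rt
Reagents that add atoms: none
Why: Et2Zn converts the C6 hydroxyl into the ethylzinc alkoxide 16, and exchange with CH2I2 gives the iodomethylzinc alkoxide 17, so the carbenoid is held on the β-face oxygen. Methylene transfer to the C1=C5 alkene is then a concerted, stereospecific [2+1] addition through the butterfly transition state of the Simmons–Smith reaction (Furukawa variant); the closest known reaction type is the hydroxyl-directed cyclopropanation of cyclic allylic alcohols, which is syn-selective for five- to seven-membered rings. The three-membered ring C1–C5–C15 closes by this internally delivered addition, with both new C–C bonds formed on the same face in one step, so the cyclopropane is cis-fused to both rings. The new stereocentres C1 and C5 are set together by the C6 carbinol: C15 enters syn to the hydroxyl, on the β face, while the bulky, non-coordinating C9 silyl ether lies on the α face. The step needs facial selectivity and enough reactivity for a tetrasubstituted alkene; the alkene is the only one in the molecule, it is electron-rich once C4 is a ketal, and tethering raises the effective concentration of the carbenoid. The spiro ketal presents one oxygen to each face and cannot bias the addition. Excess reagent below room temperature is used to outrun O-methylation of the zinc alkoxide.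

Step 12
Reactants: 18 (1S,5R,6R,9R)-9-[(tert-butyldimethylsilyl)oxy]-4,4-(ethylenedioxy)-5,15-cyclo-11,12,13,14-tetranordaucan-6-ol
Product: 19 (1S,5R,6R,9R)-9-[(tert-butyldimethylsilyl)oxy]-6-hydroxy-5,15-cyclo-11,12,13,14-tetranordaucan-4-one
Conditions: pyridinium p-toluenesulfonate, acetone/H2O, 45 °C
Reagents that add atoms: water, O
Why: Mild acid hydrolysis of the dioxolane, whose oxocarbenium ion is stabilised by the adjacent cyclopropane; the acid is too weak to ionise the cyclopropylcarbinol or to cleave the secondary silyl ether.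

Step 13
Reactants: 19 (1S,5R,6R,9R)-9-[(tert-butyldimethylsilyl)oxy]-6-hydroxy-5,15-cyclo-11,12,13,14-tetranordaucan-4-one
Product: 21 (1R,5S,6R,9R)-9-[(tert-butyldimethylsilyl)oxy]-6-hydroxy-11,12,13,14-tetranordaucan-4-one, via dilithium enolate 20 (not isolated)
Conditions: Li, NH3 (l)/THF, −78 °C; then solid NH4Cl
Reagents that add atoms: none
Why: Dissolving-metal reduction of a cyclopropyl ketone cleaves the bond that overlaps with the carbonyl π system, here the external C5–C15 bond of the bicyclo[3.1.0]hexan-2-one unit, so C15 becomes the methyl group on C1. The enolate 20 is protonated on quenching from the α face, opposite the adjacent C15 methyl, giving the trans ring fusion; the C6 oxygen is present as its lithium alkoxide and does not eliminate.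

Step 14
Reactants: 21 (1R,5S,6R,9R)-9-[(tert-butyldimethylsilyl)oxy]-6-hydroxy-11,12,13,14-tetranordaucan-4-one
Product: 22 (1R,4R,5S,6R,9R)-9-[(tert-butyldimethylsilyl)oxy]-14-nordaucane-4,6-diol
Conditions: i-PrMgCl (4 equiv), anhydrous CeCl3, THF, −78 → 0 °C
Reagents that add atoms: isopropylmagnesium chloride, CC(C)[Mg]Cl
Why: Organocerium addition (Imamoto conditions) suppresses enolisation and β-hydride reduction of the hindered cyclopentanone; the β face of the carbonyl is shielded by the C15 methyl and by C6, so the isopropyl group should enter from the α face and leave the C4 hydroxyl β.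

Step 15
Reactants: 22 (1R,4R,5S,6R,9R)-9-[(tert-butyldimethylsilyl)oxy]-14-nordaucane-4,6-diol
Product: 23 (1R,4R,5S,6R,9R)-14-nordaucane-4,6,9-triol
Conditions: Bu4NF, THF, rt
Reagents that add atoms: none
Why: Fluoride-mediated desilylation; it is done before any aryl silyl ether or ester is present, so no selectivity problem arises.

Step 16
Reactants: 23 (1R,4R,5S,6R,9R)-14-nordaucane-4,6,9-triol
Product: 24 (1R,4R,5R)-4-hydroxy-14-nordaucane-6,9-dione
Conditions: Dess–Martin periodinane (3 equiv), NaHCO3, CH2Cl2, rt
Reagents that add atoms: none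
Why: Dess–Martin oxidation of both secondary alcohols in one operation; the tertiary alcohol is inert and the neutral buffered medium avoids retro-aldol cleavage of the new β-hydroxy ketone and epimerisation at C5.

Step 17
Reactants: 24 (1R,4R,5R)-4-hydroxy-14-nordaucane-6,9-dione
Product: 26 (1R,4R,5S,6S)-4,6-dihydroxy-14-nordaucan-9-one, via alkoxyborohydride 25 (not isolated)
Conditions: Me4NBH(OAc)3 (5 equiv), MeCN/AcOH (1:1), −30 °C
Reagents that add atoms: none
Why: Evans–Saksena reduction: ligand exchange at the C4 hydroxyl gives the alkoxyborohydride 25, which delivers hydride within the molecule through a six-membered chair to the β face of the C6 carbonyl, so the new hydroxyl is α (6S, anti to the C4 hydroxyl). Triacetoxyborohydride does not reduce an unassisted ketone, so the C9 carbonyl is retained.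

Step 18
Reactants: 27 4-hydroxybenzoic acid
Product: 29 4-{[tert-butyl(dimethyl)silyl]oxy}benzoic acid, via bis-silylated acid 28 (not isolated)
Conditions: t-BuMe2SiCl (2.2 equiv), imidazole, DMF, rt; then AcOH/THF/H2O, rt
Reagents that add atoms: tert-butyldimethylsilyl chloride, CC(C)(C)[Si](C)(C)Cl
Why: Exhaustive silylation followed by selective hydrolysis of the labile silyl ester; the aryl silyl ether is stable to dilute acetic acid.

Step 19
Reactants: 26 (1R,4R,5S,6S)-4,6-dihydroxy-14-nordaucan-9-one; 29 4-{[tert-butyl(dimethyl)silyl]oxy}benzoic acid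
Product: 31 (1R,4R,5S,6S)-4-hydroxy-9-oxo-14-nordaucan-6-yl 4-{[tert-butyl(dimethyl)silyl]oxy}benzoate, via mixed anhydride 30 (not isolated)
Conditions: 2,4,6-trichlorobenzoyl chloride, Et3N, THF, rt; then 26, 4-(dimethylamino)pyridine, toluene, 40 °C
Reagents that add atoms: none
Why: Yamaguchi esterification, suited to a hindered secondary alcohol; the tertiary C4 hydroxyl does not acylate, and the configuration at C6 is retained because only the O–H bond is broken.

Step 20
Reactants: 31 (1R,4R,5S,6S)-4-hydroxy-9-oxo-14-nordaucan-6-yl 4-{[tert-butyl(dimethyl)silyl]oxy}benzoate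
Product: 34 (1R,4R,5S,6S)-4-hydroxy-9-oxodauc-8(14)-en-6-yl 4-{[tert-butyl(dimethyl)silyl]oxy}benzoate, via Mannich base 32 (not isolated), via trimethylammonium iodide 33 (not isolated)
Conditions: LiN(i-Pr)2 (2.2 equiv), THF, −78 °C; CH2=NMe2+ I−, −78 → 0 °C; then MeI, CH2Cl2, rt; 1,8-diazabicyclo[5.4.0]undec-7-ene, rt
Reagents that add atoms: N,N-dimethylmethyleneiminium iodide, C=[N+](C)C.[I-]
Why: Kinetic deprotonation after the alkoxide forms takes the less hindered C8 hydrogen (C10 is neopentyl); Mannich reaction with Eschenmoser's salt, N-methylation and E1cB elimination give the α-methylene ketone. The aryl ester has no α-hydrogen and the iminium salt traps the enolate at −78 °C.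

Step 21
Reactants: 34 (1R,4R,5S,6S)-4-hydroxy-9-oxodauc-8(14)-en-6-yl 4-{[tert-butyl(dimethyl)silyl]oxy}benzoate
Product: 35 (1R,4R,5S,6S,9R)-4,9-dihydroxydauc-8(14)-en-6-yl 4-{[tert-butyl(dimethyl)silyl]oxy}benzoate
Conditions: NaBH4, CeCl3·7H2O, MeOH, −78 °C
Reagents that add atoms: none
Why: Luche reduction gives 1,2-addition to the enone only. Hydride should arrive on the α face, away from the axial C15 methyl that is 1,3-related to C9, placing the new hydroxyl β (9R).

Step 22
Reactants: 35 (1R,4R,5S,6S,9R)-4,9-dihydroxydauc-8(14)-en-6-yl 4-{[tert-butyl(dimethyl)silyl]oxy}benzoate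
Product: 36 (1R,4R,5S,6S,9S)-4-hydroxy-9-[(4-nitrobenzoyl)oxy]dauc-8(14)-en-6-yl 4-{[tert-butyl(dimethyl)silyl]oxy}benzoate
Conditions: 4-O2NC6H4CO2H, PPh3, diisopropyl azodicarboxylate, toluene, 0 °C → rt
Reagents that add atoms: 4-nitrobenzoic acid, OC(=O)c1ccc(cc1)[N+]([O-])=O
Why: Mitsunobu inversion: the carboxylate displaces the alkoxyphosphonium group by SN2 from the open α face, giving the 9S ester; the acidic 4-nitrobenzoic acid is the standard partner for hindered secondary alcohols, and the tertiary C4 hydroxyl does not react.

Step 23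
Reactants: 36 (1R,4R,5S,6S,9S)-4-hydroxy-9-[(4-nitrobenzoyl)oxy]dauc-8(14)-en-6-yl 4-{[tert-butyl(dimethyl)silyl]oxy}benzoate
Product: 37 ferugin, (1R,4R,5S,6S,9S)-4,9-dihydroxydauc-8(14)-en-6-yl 4-hydroxybenzoate
Conditions: K2CO3, MeOH, 0 °C → rt; aq NH4Cl
Reagents that add atoms: none
Why: Base-mediated methanolysis: the aryl silyl ether is cleaved first, and the resulting phenoxide deactivates the C6 benzoate toward methoxide, whereas the electron-poor 4-nitrobenzoate is transesterified; no stereocentre is touched.

## Compound list

1 | cyclopent-2-en-1-one | O=C1C=CCC1 | starting material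
2 | 3-(phenylsulfonyl)cyclopentan-1-one (racemic) | O=C1CCC(C1)S(=O)(=O)c1ccccc1 | intermediate
3 | 7-(phenylsulfonyl)-1,4-dioxaspiro[4.4]nonane (racemic) | O=S(=O)(c1ccccc1)C1CCC2(C1)OCCO2 | intermediate
4 | (R)-2-(but-3-en-1-yl)oxirane | C=CCC[C@@H]1CO1 | starting material
5 | (2R)-1-[7-(phenylsulfonyl)-1,4-dioxaspiro[4.4]nonan-7-yl]hex-5-en-2-ol (both configurations at the sulfone carbon) | C=CCC[C@@H](O)CC1(CCC2(C1)OCCO2)S(=O)(=O)c1ccccc1 | intermediate (not isolated)
6 | 3-[(2R)-2-hydroxyhex-5-en-1-yl]-3-(phenylsulfonyl)cyclopentan-1-one (both configurations at the sulfone carbon) | C=CCC[C@@H](O)CC1(CCC(=O)C1)S(=O)(=O)c1ccccc1 | intermediate (not isolated)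
7 | 3-[(2R)-2-hydroxyhex-5-en-1-yl]cyclopent-2-en-1-one | C=CCC[C@@H](O)CC1=CC(=O)CC1 | intermediate
8 | 3-[(2R)-2-{[tert-butyl(dimethyl)silyl]oxy}hex-5-en-1-yl]cyclopent-2-en-1-one | C=CCC[C@@H](O[Si](C)(C)C(C)(C)C)CC1=CC(=O)CC1 | intermediate
9 | 3-[(2R)-2-{[tert-butyl(dimethyl)silyl]oxy}hex-5-en-1-yl]-2-iodocyclopent-2-en-1-one | C=CCC[C@@H](O[Si](C)(C)C(C)(C)C)CC1=C(I)C(=O)CC1 | intermediate
10 | tert-butyl{[(2R)-1-(6-iodo-1,4-dioxaspiro[4.4]non-6-en-7-yl)hex-5-en-2-yl]oxy}dimethylsilane | C=CCC[C@@H](O[Si](C)(C)C(C)(C)C)CC1=C(I)C2(CC1)OCCO2 | intermediate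
11 | (4R)-4-{[tert-butyl(dimethyl)silyl]oxy}-5-(6-iodo-1,4-dioxaspiro[4.4]non-6-en-7-yl)pentanal | O=CCC[C@@H](O[Si](C)(C)C(C)(C)C)CC1=C(I)C2(CC1)OCCO2 | intermediate
12 | (9R)-9-[(tert-butyldimethylsilyl)oxy]-4,4-(ethylenedioxy)-11,12,13,14,15-pentanordauc-1(5)-en-6-ol (both C6 epimers) | OC1CC[C@@H](O[Si](C)(C)C(C)(C)C)CC2=C1C3(CC2)OCCO3 | intermediate
13 | (9R)-9-[(tert-butyldimethylsilyl)oxy]-4,4-(ethylenedioxy)-11,12,13,14,15-pentanordauc-1(5)-en-6-one | O=C1CC[C@@H](O[Si](C)(C)C(C)(C)C)CC2=C1C3(CC2)OCCO3 | intermediate
14 | (6R,9R)-9-[(tert-butyldimethylsilyl)oxy]-4,4-(ethylenedioxy)-11,12,13,14,15-pentanordauc-1(5)-en-6-ol | C1C[C@@H](O)C2=C(CCC23OCCO3)C[C@@H]1O[Si](C)(C)C(C)(C)C | intermediate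
15 | diiodomethane | ICI | starting material
16 | ethylzinc alkoxide of 14 (O6–Zn–Et) | C1C[C@@H](O[Zn]CC)C2=C(CCC23OCCO3)C[C@@H]1O[Si](C)(C)C(C)(C)C | intermediate (not isolated)
17 | iodomethylzinc alkoxide of 14 (O6–Zn–CH2I) | C1C[C@@H](O[Zn]CI)C2=C(CCC23OCCO3)C[C@@H]1O[Si](C)(C)C(C)(C)C | intermediate (not isolated)
18 | (1S,5R,6R,9R)-9-[(tert-butyldimethylsilyl)oxy]-4,4-(ethylenedioxy)-5,15-cyclo-11,12,13,14-tetranordaucan-6-ol | C1C[C@@H](O)[C@@]23C[C@@]2(CCC34OCCO4)C[C@@H]1O[Si](C)(C)C(C)(C)C | intermediate
19 | (1S,5R,6R,9R)-9-[(tert-butyldimethylsilyl)oxy]-6-hydroxy-5,15-cyclo-11,12,13,14-tetranordaucan-4-one | C1C[C@@H](O)[C@@]23C[C@@]2(CCC3=O)C[C@@H]1O[Si](C)(C)C(C)(C)C | intermediate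
20 | dilithium C4(5)-enolate C6-alkoxide of 21 | C1C[C@@H](O[Li])C2=C(O[Li])CC[C@]2(C)C[C@@H]1O[Si](C)(C)C(C)(C)C | intermediate (not isolated)
21 | (1R,5S,6R,9R)-9-[(tert-butyldimethylsilyl)oxy]-6-hydroxy-11,12,13,14-tetranordaucan-4-one | C1C[C@@H](O)[C@@H]2[C@](C)(CCC2=O)C[C@@H]1O[Si](C)(C)C(C)(C)C | intermediate
22 | (1R,4R,5S,6R,9R)-9-[(tert-butyldimethylsilyl)oxy]-14-nordaucane-4,6-diol | C1C[C@@H](O)[C@@H]2[C@](C)(CC[C@@]2(O)C(C)C)C[C@@H]1O[Si](C)(C)C(C)(C)C | intermediate
23 | (1R,4R,5S,6R,9R)-14-nordaucane-4,6,9-triol | C1C[C@@H](O)[C@@H]2[C@](C)(CC[C@@]2(O)C(C)C)C[C@@H]1O | intermediate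
24 | (1R,4R,5R)-4-hydroxy-14-nordaucane-6,9-dione | O=C1CCC(=O)[C@@H]2[C@](C)(CC[C@@]2(O)C(C)C)C1 | intermediate
25 | tetramethylammonium diacetoxy(hydrido)borate bound through O4 of 24 | O=C1CCC(=O)[C@@H]2[C@](C)(CC[C@@]2(O[BH-](OC(C)=O)OC(C)=O)C(C)C)C1.C[N+](C)(C)C | intermediate (not isolated)
26 | (1R,4R,5S,6S)-4,6-dihydroxy-14-nordaucan-9-one | O=C1CC[C@H](O)[C@@H]2[C@](C)(CC[C@@]2(O)C(C)C)C1 | intermediate
27 | 4-hydroxybenzoic acid | OC(=O)c1ccc(O)cc1 | starting material
28 | tert-butyldimethylsilyl 4-{[tert-butyl(dimethyl)silyl]oxy}benzoate | CC(C)(C)[Si](C)(C)OC(=O)c1ccc(O[Si](C)(C)C(C)(C)C)cc1 | intermediate (not isolated)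
29 | 4-{[tert-butyl(dimethyl)silyl]oxy}benzoic acid | OC(=O)c1ccc(O[Si](C)(C)C(C)(C)C)cc1 | intermediate
30 | 4-{[tert-butyl(dimethyl)silyl]oxy}benzoic 2,4,6-trichlorobenzoic anhydride | CC(C)(C)[Si](C)(C)Oc1ccc(cc1)C(=O)OC(=O)c1c(Cl)cc(Cl)cc1Cl | intermediate (not isolated)
31 | (1R,4R,5S,6S)-4-hydroxy-9-oxo-14-nordaucan-6-yl 4-{[tert-butyl(dimethyl)silyl]oxy}benzoate | O=C1CC[C@H](OC(=O)c3ccc(O[Si](C)(C)C(C)(C)C)cc3)[C@@H]2[C@](C)(CC[C@@]2(O)C(C)C)C1 | intermediate
32 | (1R,4R,5S,6S)-14-(dimethylamino)-4-hydroxy-9-oxodaucan-6-yl 4-{[tert-butyl(dimethyl)silyl]oxy}benzoate (C8 epimers) | CN(C)CC1C[C@H](OC(=O)c3ccc(O[Si](C)(C)C(C)(C)C)cc3)[C@@H]2[C@](C)(CC[C@@]2(O)C(C)C)CC1=O | intermediate (not isolated)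
33 | N,N,N-trimethylammonium iodide of 32 (C14–NMe3+ I−) | C[N+](C)(C)CC1C[C@H](OC(=O)c3ccc(O[Si](C)(C)C(C)(C)C)cc3)[C@@H]2[C@](C)(CC[C@@]2(O)C(C)C)CC1=O.[I-] | intermediate (not isolated)
34 | (1R,4R,5S,6S)-4-hydroxy-9-oxodauc-8(14)-en-6-yl 4-{[tert-butyl(dimethyl)silyl]oxy}benzoate | C=C1C[C@H](OC(=O)c3ccc(O[Si](C)(C)C(C)(C)C)cc3)[C@@H]2[C@](C)(CC[C@@]2(O)C(C)C)CC1=O | intermediate
35 | (1R,4R,5S,6S,9R)-4,9-dihydroxydauc-8(14)-en-6-yl 4-{[tert-butyl(dimethyl)silyl]oxy}benzoate | C=C1C[C@H](OC(=O)c3ccc(O[Si](C)(C)C(C)(C)C)cc3)[C@@H]2[C@](C)(CC[C@@]2(O)C(C)C)C[C@H]1O | intermediate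
36 | (1R,4R,5S,6S,9S)-4-hydroxy-9-[(4-nitrobenzoyl)oxy]dauc-8(14)-en-6-yl 4-{[tert-butyl(dimethyl)silyl]oxy}benzoate | C=C1C[C@H](OC(=O)c3ccc(O[Si](C)(C)C(C)(C)C)cc3)[C@@H]2[C@](C)(CC[C@@]2(O)C(C)C)C[C@@H]1OC(=O)c1ccc(cc1)[N+]([O-])=O | intermediate
37 | ferugin, (1R,4R,5S,6S,9S)-4,9-dihydroxydauc-8(14)-en-6-yl 4-hydroxybenzoate | C=C1C[C@H](OC(=O)c2ccc(O)cc2)[C@@H]2[C@](C)(CC[C@@]2(O)C(C)C)C[C@@H]1O | target

## Step count and least certain steps

Total step count: 23. Longest linear sequence: 22 (steps 1–17 and 19–23; step 18 is a one-step side branch).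

**Step 11 (key step).** The most likely failure is slow methylene transfer to the hindered tetrasubstituted alkene. O-methylation of the zinc alkoxide could then take over, or zinc iodide could open the ketal. Facial selectivity could also erode if the carbenoid is guided by a ketal oxygen and not by the C6 alkoxide. Fallback, from enone 13, returning at 18: a Corey–Chaykovsky reaction with dimethylsulfoxonium methylide (trimethylsulfoxonium iodide, NaH, DMSO) would add C15 to C1 from the face opposite the C9 silyl ether and close onto C5. This gives the cyclopropyl ketone (1S,5R,9R)-9-[(tert-butyldimethylsilyl)oxy]-4,4-(ethylenedioxy)-5,15-cyclo-11,12,13,14-tetranordaucan-6-one F1. Reduction with NaBH4, with hydride arriving anti to the cyclopropane methylene, would then give 18.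

**Step 14.** The hindered, enolisable cyclopentanone may be deprotonated or reduced by β-hydride transfer from the isopropyl reagent, leaving unreacted ketone or the secondary C4 alcohol. Fallback, from 21, returning at 22: addition of isopropenylmagnesium bromide with CeCl3, a nucleophile with no β-hydride to transfer, would give (1R,4S,5S,6R,9R)-9-[(tert-butyldimethylsilyl)oxy]-14-nordauc-11-ene-4,6-diol F2. Hydrogenation (H2, PtO2, EtOAc) of its only alkene would then give 22.

**Step 17.** Ligand exchange at the tertiary C4 hydroxyl may be slow, so that internal hydride delivery does not outrun slow reduction of the C9 ketone through the new C6 hydroxyl. The hindered β face could also be avoided, giving the 6β epimer. Fallback, from 22, returning at 31: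
- A Mitsunobu esterification with acid 29 (PPh3, diisopropyl azodicarboxylate) would invert C6 directly and give (1R,4R,5S,6S,9R)-9-[(tert-butyldimethylsilyl)oxy]-4-hydroxy-14-nordaucan-6-yl 4-{[tert-butyl(dimethyl)silyl]oxy}benzoate F3.
- Acid-catalysed methanolysis (camphorsulfonic acid, MeOH) would cleave the alkyl silyl ether, but not the aryl silyl ether, to give (1R,4R,5S,6S,9R)-4,9-dihydroxy-14-nordaucan-6-yl 4-{[tert-butyl(dimethyl)silyl]oxy}benzoate F4.
- Dess–Martin oxidation would then give 31.

**Step 20.** Deprotonation may be unselective between C8 and C10. The lithium enolate may also attack the C6 ester carbonyl (O to C aroyl transfer through a five-membered transition state) before it is trapped. Fallback, from 31, returning at 34: direct acid-mediated α-methylenation with paraformaldehyde and N-methylanilinium trifluoroacetate in THF at reflux. This proceeds through the enol by Mannich reaction and elimination, forms no enolate, and adds no new compound.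

**Step 22.** Displacement at the allylic C9 may go with allylic transposition (attack at C14) or with elimination to a diene. The step also rests on the facial course assumed for step 21. Fallback, from 34, returning at 37: a reagent-controlled reduction with (R)-1-methyl-3,3-diphenyltetrahydro-1H,3H-pyrrolo[1,2-c][1,3,2]oxazaborole and catecholborane, the alkenyl carbon C8 acting as the large group, would give (1R,4R,5S,6S,9S)-4,9-dihydroxydauc-8(14)-en-6-yl 4-{[tert-butyl(dimethyl)silyl]oxy}benzoate F5 directly. K2CO3 in MeOH would then remove the silyl group to give 37.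

## Further compounds

F1 | step 11 | (1S,5R,9R)-9-[(tert-butyldimethylsilyl)oxy]-4,4-(ethylenedioxy)-5,15-cyclo-11,12,13,14-tetranordaucan-6-one | C1CC(=O)[C@@]23C[C@@]2(CCC34OCCO4)C[C@@H]1O[Si](C)(C)C(C)(C)C
F2 | step 14 | (1R,4S,5S,6R,9R)-9-[(tert-butyldimethylsilyl)oxy]-14-nordauc-11-ene-4,6-diol | C1C[C@@H](O)[C@@H]2[C@](C)(CC[C@@]2(O)C(C)=C)C[C@@H]1O[Si](C)(C)C(C)(C)C
F3 | step 17 | (1R,4R,5S,6S,9R)-9-[(tert-butyldimethylsilyl)oxy]-4-hydroxy-14-nordaucan-6-yl 4-{[tert-butyl(dimethyl)silyl]oxy}benzoate | C1C[C@H](OC(=O)c3ccc(O[Si](C)(C)C(C)(C)C)cc3)[C@@H]2[C@](C)(CC[C@@]2(O)C(C)C)C[C@@H]1O[Si](C)(C)C(C)(C)C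
F4 | step 17 | (1R,4R,5S,6S,9R)-4,9-dihydroxy-14-nordaucan-6-yl 4-{[tert-butyl(dimethyl)silyl]oxy}benzoate | C1C[C@H](OC(=O)c3ccc(O[Si](C)(C)C(C)(C)C)cc3)[C@@H]2[C@](C)(CC[C@@]2(O)C(C)C)C[C@@H]1O
F0 | step 20 | none | none
F5 | step 22 | (1R,4R,5S,6S,9S)-4,9-dihydroxydauc-8(14)-en-6-yl 4-{[tert-butyl(dimethyl)silyl]oxy}benzoate | C=C1C[C@H](OC(=O)c3ccc(O[Si](C)(C)C(C)(C)C)cc3)[C@@H]2[C@](C)(CC[C@@]2(O)C(C)C)C[C@@H]1O
A1 | alternative 1 | 3-methyl-3-(4-methyl-3-oxopentyl)cycloheptane-1,5-dione 5-ethylene ketal, C1 configured as in the target (daucane C6 ketone, C9 ketal) | O=C1C[C@](C)(CCC(=O)C(C)C)CC2(CC1)OCCO2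
A2 | alternative 1 | trans-fused 4-hydroxy-14-nordaucan-6-one with the C9 carbonyl as ethylene ketal | C1CC(=O)[C@@H]3[C@](C)(CC[C@@]3(O)C(C)C)CC12OCCO2
A3 | alternative 2 | 1-[1-(tert-butyldimethylsilyloxy)vinyl]-2-methyl-5-(propan-2-yl)-5-(triethylsilyloxy)cyclopent-1-ene | C=C(O[Si](C)(C)C(C)(C)C)C1=C(C)CC[C@@]1(O[Si](CC)(CC)CC)C(C)C
A4 | alternative 2 | methyl 2-diazobut-3-enoate | COC(=O)C(=[N+]=[N-])C=C
A5 | alternative 2 | bicyclic cyclohepta-1,4-diene with the C14 ester on C8, C6 silyl enol ether, C4 triethylsilyl ether and quaternary C1 | COC(=O)C1=CC[C@@]2(C)CC[C@@](O[Si](CC)(CC)CC)(C(C)C)C2=C(O[Si](C)(C)C(C)(C)C)C1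
A6 | alternative 3 | (E)-configured acyclic isopropyl ketone with C1=C5 alkene, C6 tert-butyldimethylsilyl ether and C9 trimethylsilyl enol ether | CC(C)C(=O)CC/C(C)=C/[C@@H](O[Si](C)(C)C(C)(C)C)CCC(=C)O[Si](C)(C)C
A7 | alternative 3 | trans-fused C9 ketone with C4 tertiary alcohol and C6 tert-butyldimethylsilyl ether | C1C[C@H](O[Si](C)(C)C(C)(C)C)[C@@H]2[C@](C)(CC[C@@]2(O)C(C)C)CC1=O
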